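**Assumption:** [(3-bromoprop-1-en-2-yl)sulfonyl]benzene (4) and 3-bromofuran-2(5H)-one (20) are taken as purchasable building blocks.

## Analysis of the target

The target is a labdane: a trans-fused decalin in which ring A is C1–C5 plus C10 with a gem-dimethyl C4, ring B is C5–C10, and C9 carries through C11–C12 a butenolide joined at its α-carbon (C13; C14 is the ring CH, C15 the OCH2, C16 the carbonyl). It has five stereocentres, C5 (S), C6 (S), C8 (R), C9 (R) and C10 (S). Taking the axial C10 methyl as β, H5 is α, the C6 acetoxy group is α and equatorial, the C8 methyl is α and equatorial, and the C9 hydroxyl is α and axial with its two-carbon chain β and equatorial; the two ring B oxygens are therefore 1,4-cis on the α face. The acetate (lost to bases and carbanions), the butenolide (base-labile, electrophilic, reducible) and the tertiary C9 alcohol (prone to dehydration) are the sensitive groups and must appear late. The hard part is the contiguous C8–C9–C10 array of a methine, a fully substituted carbinol and a quaternary carbon, together with a second quaternary carbon (C4) next to the ring-fusion carbon C5. The strategy rests on the fact that ring B maps atom for atom onto (R)-carvone: its carbonyl is C9, its enone methyl sits on C8, its stereocentre is C5 in the right absolute sense, and its isopropenyl group is C4 with one methyl and a CH2 that becomes the second methyl once it accepts a hydrogen atom. Only the C10 methyl and the C1–C3 bridge are missing, and both can be attached at the α' carbon of carvone, so that a radical at C4 can close ring A.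

## Retrosynthetic reasoning

**C6 acetate and silyl ether.** The acetyl C–O bond of 25 is cut last, giving diol 23 and acetic anhydride 24. An ester at C6 would not survive the carbanion and ylide steps, whereas the tertiary axial C9 hydroxyl is too hindered to acylate, so the final acylation needs no protection. Diol 23 comes from silyl ether 22 by fluoride cleavage.

**C12–C13.** The bond between the side-chain CH2 and the α-carbon of the butenolide is cut, leading to vinyl carbinol 19 and the intact bromobutenolide 20. The forward reaction is a hydroboration to the alkylborane 21 followed by palladium-catalysed coupling. It brings in the heterocycle at its final oxidation level, so no oxidation, reduction or double-bond shift is needed afterwards.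

**C11–C12 and the C9 carbinol.** The vinyl carbinol 19 is traced to the spiro-epoxide 17 and the one-carbon ylide precursor 18, and 17 to the exocyclic alkene 16. The reason for this detour is facial bias. The axial C10 methyl sits next to C9 on the β face, so reagents approach C9 from the α face. A side-chain carbanion added to a C9 ketone would therefore end up α with the hydroxyl β, the wrong epimer. Installing carbon first as a stereochemically neutral methylidene and oxygen second, from the α face with a peracid, turns the same bias into the correct configuration (oxygen α, C11 β).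

**C9=C11 and the sulfone.** Alkene 16 comes from sulfone 15 by reductive C–S cleavage, and 15 from ketone 12 and the silylmethyl carbanion 13 through the β-hydroxysilane 14. The sulfone is removed only here, because at every earlier stage an enone or ketone would be reduced by the electron-transfer conditions that cleave an alkyl aryl sulfone.

**C8.** Ketone 12 is the hydrogenation product of enone 10 after equilibration of the kinetic epimer 11. Keeping the C9 carbonyl until C8 is set means the methyl configuration is under thermodynamic control (equatorial, away from the C10 methyl).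

**C6–O.** Silyl ether 10 comes from alcohol 9, and the C6–O bond of 9 is cut back to enone 6 through the silyl dienol ether 7 and its epoxide 8. C6 is the γ-position of the carvone enone and the only site that can be enolised, since C10 is quaternary. A route through a C6 ketone was not taken, because hydrides attack C6 from the open α face and give the axial 6β-alcohol. Electrophilic oxygen, by contrast, arrives from that same α face and gives the equatorial 6α-alcohol directly.

**C3–C4 (ring A).** Enone sulfone 6 is opened at the C3–C4 bond to give 5, in which C4 is still the isopropenyl carbon and C1–C3 is a 2-sulfonylallyl arm on C10. The cut is placed here because it reduces the decalin to a carvone bearing two substituents on one carbon. The forward reaction has to generate a tertiary radical at C4 selectively and make the most hindered C–C bond of ring A, with no new stereocentre to control.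

**C10 substituents.** Compound 5 comes from 6-methylcarvone 3 and the allylic bromide 4, and 3 from (R)-carvone 1 and iodomethane 2. Both are enolate alkylations at the α' carbon. The second must occur anti to the isopropenyl group, which fixes C10 and with it the trans ring fusion.

## Alternatives that were turned down

**Alternative 1:** Both ring B carbon–oxygen bonds (C6–O and C9–O) are cut at once and traced to molecular oxygen. The precursor is the ring B diene A1 (C6=C7 and C8=C9), which already carries a two-carbon acetal chain on C9. The forward key step is a sensitised photooxygenation: cycloaddition across C6 and C9 from the α face gives the endoperoxide A2, and O–O reduction would give the 6α,9α-diol.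
- For it: one step sets both oxygen stereocentres with the correct 1,4-cis relation and configures the C9 carbinol without any addition to a hindered ketone. On this point it is stronger than the chosen route, which needs two separate α-face oxidations (steps 4 and 9).
- Against it: the C7=C8 alkene left in A2 must be hydrogenated to set C8 with no carbonyl nearby to correct the outcome. Delivery of hydrogen from the open α face (or directed by the two α-hydroxyls) would push the methyl β and axial, the wrong epimer.
- Against it: A1 is itself a complete, correctly fused decalin with a tetrasubstituted diene terminus, so the key step leaves the construction of the skeleton unsolved. Ene reaction at the allylic methyl would compete with cycloaddition at the hindered C9 terminus.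
- Comparison: the chosen route builds the whole carbocycle in three steps and keeps C8 correctable through the C9 ketone.

**Alternative 2:** The C9–C10 bond is cut. The precursor is the δ-lactone A3, whose ring oxygen sits on an allylic carbon (C6) bearing a 2,6,6-trimethylcyclohexenyl group. Enolisation and O-silylation, then a sigmatropic ring contraction through a boat transition state, would give the carboxylic acid A4 with ring B closed and a C5=C6 double bond.
- For it: the most congested bond of the molecule and two adjacent fully substituted carbons are made in one stereospecific step, with chirality relayed from the lactone carbinol. The C5=C6 alkene of A4 would allow a hydroboration from the α face that sets H5 and the 6α-hydroxyl together. On C5/C6 this is more direct than the chosen route.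
- Against it: the migrating terminus is a tetrasubstituted ring alkene carbon flanked by the gem-dimethyl group, and bonding there through a boat is severely strained.
- Against it: C9 arrives carrying a carboxyl carbon that must be excised and replaced by hydroxyl with retention, which costs several steps. A3 also needs two stereocentres set beforehand.
- Comparison: the chosen route draws C5 from the chiral pool, sets C10 by a substrate-controlled alkylation, and removes nothing but a sulfone. It is clearly shorter.

**Alternative 3:** Ring B is traced to a five-membered ring. C8 with its methyl is removed from between C9 and C7, leaving the hydrindenone A5, which an amino-acid-catalysed annulation could supply in either enantiomeric series. The forward key step is a Lewis-acid-promoted homologation of the C9 ketone with the diazoalkane that carries the C8 methyl. Migration of the C7 methylene would give the octalenone A6.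
- For it: the quaternary C10 comes from a very reliable asymmetric annulation that does not depend on the chiral pool. The C8 methyl and C9 ketone arrive together, and the C5=C6 alkene again offers hydroboration to H5α and 6α-OH. On the freedom to choose the enantiomer and on C5/C6 it is stronger.
- Against it: the homologation must discriminate between migration of C7 and of quaternary C10, avoid epoxide formation and double insertion, and not let the β,γ-unsaturated ketone slip into conjugation under the Lewis acid.
- Against it: the diazoalkane is hazardous and must be generated fresh. Reaching A5 requires gem-dimethylation and removal of a ring A carbonyl in the presence of the cyclopentanone, and the C9 carbinol problem remains exactly as in the chosen route.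
- Comparison: the chosen route reaches the corresponding ring B ketone with C5, C8 and C10 in place in fewer steps and without a regiochemical question in the ring-forming event.

Key step: step 3

## Route

Step 1
Reactants: 1 (R)-carvone; 2 iodomethane
Product: 3 (5R,6S)-6-methylcarvone (methyl trans to isopropenyl; the minor cis epimer is carried along)
Conditions: LiN(i-Pr)2 (LDA), THF, −78 °C; MeI, −78 → 0 °C
Reagents that add atoms: iodomethane 2, SMILES CI
Why: Kinetic deprotonation of the enone at the α' carbon (C10) gives the cross-conjugated lithium dienolate, and its C-methylation (enolate alkylation) occurs mainly anti to the neighbouring isopropenyl group; the configuration of this centre is not critical because step 2 passes through the planar enolate again.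

Step 2
Reactants: 3 (5R,6S)-6-methylcarvone; 4 [(3-bromoprop-1-en-2-yl)sulfonyl]benzene
Product: 5 (5S,6S)-2,6-dimethyl-6-[2-(phenylsulfonyl)prop-2-en-1-yl]-5-(prop-1-en-2-yl)cyclohex-2-en-1-one (sulfonylallyl arm trans to isopropenyl)
Conditions: LDA, THF, −78 → −20 °C; then 4, DMPU, −78 → −20 °C
Reagents that add atoms: [(3-bromoprop-1-en-2-yl)sulfonyl]benzene 4, SMILES C=C(CBr)S(=O)(=O)c1ccccc1
Why: The tetrasubstituted lithium enolate of 3 is C-alkylated by 4 (direct displacement or addition–elimination, both giving the same product) on the face anti to the isopropenyl group on the adjacent C5, which sets quaternary C10 with the arm trans to the C4 unit and the methyl cis to it; this substrate-controlled second alkylation of 6-alkylcarvones is well established.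

Step 3
Reactants: 5 (5S,6S)-2,6-dimethyl-6-[2-(phenylsulfonyl)prop-2-en-1-yl]-5-(prop-1-en-2-yl)cyclohex-2-en-1-one
Product: 6 trans-fused 2α-(phenylsulfonyl)-4,4,8,10β-tetramethyl-5αH-Δ7-octalin-9-one
Conditions: Fe(acac)3 (30 mol %), PhSiH3, EtOH/(CH2OH)2 (5:1), 60 °C
Reagents that add atoms: none
Why: The iron hydride formed from Fe(acac)3, PhSiH3 and ethanol transfers a hydrogen atom to the CH2 terminus of the isopropenyl group, the only electron-rich 1,1-disubstituted alkene, and so creates the tertiary C4 radical with both methyls in place. This nucleophilic radical adds to the unsubstituted β-carbon (C3) of the vinyl sulfone, forming the C3–C4 bond and closing ring A in a 6-endo-trig mode through a chair-like transition state; the α-sulfonyl radical is then reduced by divalent iron to the carbanion and protonated by the solvent, which returns trivalent iron. The closest known reaction type is the iron-hydride hydrogen-atom-transfer reductive coupling of unactivated 1,1-disubstituted alkenes with vinyl sulfones and enones, including intramolecular cases that form quaternary carbons. No lasting stereocentre is created: C4 carries two methyls, C2 should form mainly as the equatorial sulfone and is erased in step 8, and the trans ring fusion is already fixed because the C4 unit on C5 and the arm on C10 are trans and both equatorial in 5. The step needs chemoselective hydrogen-atom transfer, secured by the electron-poor character of the enone and vinyl sulfone alkenes, and 6-endo rather than 5-exo closure, secured by polarity because 5-exo attack would hit the sulfone-bearing carbon and leave a primary radical.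

Step 4
Reactants: 6 trans-fused 2α-(phenylsulfonyl)-4,4,8,10β-tetramethyl-5αH-Δ7-octalin-9-one
Product: 9 6α-hydroxy-2α-(phenylsulfonyl)-4,4,8,10β-tetramethyl-5αH-Δ7-octalin-9-one, via silyl dienol ether 7 (not isolated), via 6α,7α-epoxy silyl enol ether 8 (not isolated)
Conditions: TBSOTf, Et3N, CH2Cl2, 0 °C; then mCPBA, NaHCO3, CH2Cl2, −20 °C; then 1 M HCl, THF, 0 °C
Reagents that add atoms: 3-chloroperbenzoic acid, SMILES OOC(=O)c1cccc(Cl)c1 (gives the C6 oxygen); tert-butyldimethylsilyl triflate, SMILES CC(C)(C)[Si](C)(C)OS(=O)(=O)C(F)(F)F (its silyl group is present only in 7 and 8)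
Why: Vinylogous Rubottom oxidation: soft enolisation can only remove a C6 hydrogen (C10 is quaternary) and gives the extended dienol ether 7, whose electron-rich terminal C6=C7 bond is epoxidised from the α face because the β face of C6 is screened by the syn-axial methyls on C4 and C10. The vinyl epoxide 8 opens with the enol ether to the Δ7-9-one, leaving an equatorial 6α-hydroxyl; the sulfone is inert.

Step 5
Reactants: 9 6α-hydroxy-2α-(phenylsulfonyl)-4,4,8,10β-tetramethyl-5αH-Δ7-octalin-9-one
Product: 10 6α-(tert-butyldimethylsilyloxy)-2α-(phenylsulfonyl)-4,4,8,10β-tetramethyl-5αH-Δ7-octalin-9-one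
Conditions: TBSCl, imidazole, DMAP (cat.), DMF, 40 °C
Reagents that add atoms: tert-butyldimethylsilyl chloride, SMILES CC(C)(C)[Si](C)(C)Cl
Why: Standard silylation of a secondary alcohol; imidazole is too weak to enolise the γ-hydroxy enone, and the silyl ether is needed to withstand the carbanion and ylide steps and to prevent isomerisation of the allylic alcohol on palladium.

Step 6
Reactants: 10 6α-(tert-butyldimethylsilyloxy)-2α-(phenylsulfonyl)-4,4,8,10β-tetramethyl-5αH-Δ7-octalin-9-one
Product: 12 6α-(tert-butyldimethylsilyloxy)-2α-(phenylsulfonyl)-4,4,8α,10β-tetramethyl-trans-decalin-9-one, via 8β-methyl ketone 11 (not isolated)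
Conditions: H2 (1 atm), Pd/C, EtOAc, rt; then NaOMe (cat.), MeOH, 50 °C
Reagents that add atoms: none
Why: Heterogeneous hydrogenation of the trisubstituted enone alkene should give mostly the 8β-methyl epimer 11 by delivery of hydrogen to the open α face. C8 is α to the ketone, so methoxide equilibration moves the methyl to the equatorial α position, the β-epimer being destabilised by a 1,3-diaxial contact with the C10 methyl.

Step 7
Reactants: 12 6α-(tert-butyldimethylsilyloxy)-2α-(phenylsulfonyl)-4,4,8α,10β-tetramethyl-trans-decalin-9-one; 13 (trimethylsilyl)methyllithium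
Product: 15 6α-(tert-butyldimethylsilyloxy)-9-methylidene-2α-(phenylsulfonyl)-4,4,8α,10β-tetramethyl-trans-decalin, via β-hydroxysilane 14 (not isolated)
Conditions: CeCl3, 13, THF, −78 → 0 °C; aqueous work-up; then KH, THF, 0 °C → rt
Reagents that add atoms: (trimethylsilyl)methyllithium 13, SMILES [Li]C[Si](C)(C)C (its CH2 becomes C11; silicon is present only in 14)
Why: Peterson olefination: the weakly basic organocerium reagent made from 13 adds to the hindered, enolisable C9 ketone without enolising it, and syn-elimination of silanolate from the potassium alkoxide of 14 gives the exocyclic C9=C11 alkene; the C9 configuration of 14 is irrelevant.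

Step 8
Reactants: 15 6α-(tert-butyldimethylsilyloxy)-9-methylidene-2α-(phenylsulfonyl)-4,4,8α,10β-tetramethyl-trans-decalin
Product: 16 6α-(tert-butyldimethylsilyloxy)-9-methylidene-4,4,8α,10β-tetramethyl-trans-decalin
Conditions: Mg, MeOH, 50 °C
Reagents that add atoms: none
Why: Single-electron (dissolving-metal) cleavage of the alkyl phenyl sulfone C–S bond followed by protonation removes the activating group at the one stage where no carbonyl group is present; the isolated 1,1-disubstituted alkene and the silyl ether are not reduced.

Step 9
Reactants: 16 6α-(tert-butyldimethylsilyloxy)-9-methylidene-4,4,8α,10β-tetramethyl-trans-decalin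
Product: 17 9α,11-epoxide of 16 (spiro-oxirane with oxygen α and axial and C11 β and equatorial)
Conditions: mCPBA, NaHCO3, CH2Cl2, 0 °C
Reagents that add atoms: 3-chloroperbenzoic acid, SMILES OOC(=O)c1cccc(Cl)c1
Why: Prilezhaev epoxidation of the exocyclic alkene; the peracid approaches from the α face, anti to the adjacent axial C10 methyl, which places the oxirane oxygen α and C11 β and so sets C9 with the configuration of the target.

Step 10
Reactants: 17 9α,11-epoxide of 16; 18 trimethylsulfonium iodide
Product: 19 6α-(tert-butyldimethylsilyloxy)-9β-ethenyl-4,4,8α,10β-tetramethyl-trans-decalin-9α-ol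
Conditions: 18 (excess), n-BuLi, THF, −10 °C → rt
Reagents that add atoms: trimethylsulfonium iodide 18, SMILES C[S+](C)C.[I-] (one CH2 becomes C12)
Why: Excess dimethylsulfonium methylide opens the oxirane at its CH2 (C11), and the resulting sulfonium betaine undergoes ylide-mediated elimination of dimethyl sulfide, a known one-carbon homologation of epoxides to allylic alcohols. C9 is not touched, so the oxygen stays α and the new vinyl group (C11=C12) is β.

Step 11
Reactants: 19 6α-(tert-butyldimethylsilyloxy)-9β-ethenyl-4,4,8α,10β-tetramethyl-trans-decalin-9α-ol; 20 3-bromofuran-2(5H)-one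
Product: 22 6α-(tert-butyldimethylsilyloxy)-9α-hydroxylabd-13-en-16,15-olide, via B-alkyl-9-borabicyclononane 21 (not isolated)
Conditions: 9-BBN dimer, THF, 0 °C → rt; then 20, PdCl2(dppf) (10 mol %), AsPh3, K3PO4, DMF/H2O, rt
Reagents that add atoms: 3-bromofuran-2(5H)-one 20, SMILES O=C1OCC=C1Br; 9-borabicyclo[3.3.1]nonane, SMILES B1C2CCCC1CCC2 (boron is present only in 21)
Why: Anti-Markovnikov hydroboration of the vinyl group puts boron on C12, and B-alkyl Suzuki–Miyaura coupling (oxidative addition of zerovalent palladium into the C–Br bond, base-assisted transmetalation, reductive elimination) forms the C12–C13 bond. α-Halo enones and α-halo butenolides are established partners in this coupling, and no stereocentre is involved.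

Step 12
Reactants: 22 6α-(tert-butyldimethylsilyloxy)-9α-hydroxylabd-13-en-16,15-olide
Product: 23 6α,9α-dihydroxylabd-13-en-16,15-olide
Conditions: HF·pyridine, pyridine, THF, 0 °C → rt
Reagents that add atoms: none
Why: Fluoride-mediated cleavage of the silyl ether under mildly acidic conditions, which leave the base-sensitive butenolide and the tertiary alcohol intact.

Step 13
Reactants: 23 6α,9α-dihydroxylabd-13-en-16,15-olide; 24 acetic anhydride
Product: 25 6α-acetoxy-9α-hydroxylabd-13-en-16,15-olide (CNP0205088.2)
Conditions: Ac2O, pyridine, DMAP (cat.), CH2Cl2, rt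
Reagents that add atoms: acetic anhydride 24, SMILES CC(=O)OC(C)=O
Why: Acylation of the secondary equatorial C6 alcohol; the tertiary axial C9 hydroxyl, flanked by C8 and quaternary C10, is not acylated under these conditions.

## Compound list

1 | (R)-carvone, (5R)-2-methyl-5-(prop-1-en-2-yl)cyclohex-2-en-1-one | CC1=CC[C@@H](C(C)=C)CC1=O | starting material
2 | iodomethane | CI | starting material
3 | (5R,6S)-2,6-dimethyl-5-(prop-1-en-2-yl)cyclohex-2-en-1-one (trans-6-methylcarvone) | CC1=CC[C@@H](C(C)=C)[C@H](C)C1=O | intermediate
4 | [(3-bromoprop-1-en-2-yl)sulfonyl]benzene | C=C(CBr)S(=O)(=O)c1ccccc1 | starting material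
5 | (5S,6S)-2,6-dimethyl-6-[2-(phenylsulfonyl)prop-2-en-1-yl]-5-(prop-1-en-2-yl)cyclohex-2-en-1-one | CC1=CC[C@@H](C(C)=C)[C@](C)(CC(=C)S(=O)(=O)c2ccccc2)C1=O | intermediate
6 | trans-fused 2α-(phenylsulfonyl)-4,4,8,10β-tetramethyl-5αH-Δ7-octalin-9-one | CC1=CC[C@H]2C(C)(C)C[C@H](S(=O)(=O)c3ccccc3)C[C@]2(C)C1=O | intermediate
7 | 9-(tert-butyldimethylsilyloxy)-6,8-diene derived from 6 (silyl dienol ether, not isolated) | CC1=C(O[Si](C)(C)C(C)(C)C)[C@@]2(C)C[C@@H](S(=O)(=O)c3ccccc3)CC(C)(C)[C@@H]2C=C1 | intermediate
8 | 6α,7α-epoxide of 7 (not isolated) | CC1=C(O[Si](C)(C)C(C)(C)C)[C@@]2(C)C[C@@H](S(=O)(=O)c3ccccc3)CC(C)(C)[C@@H]2[C@H]3O[C@H]31 | intermediate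
9 | 6α-hydroxy-2α-(phenylsulfonyl)-4,4,8,10β-tetramethyl-5αH-Δ7-octalin-9-one | CC1=C[C@H](O)[C@H]2C(C)(C)C[C@H](S(=O)(=O)c3ccccc3)C[C@]2(C)C1=O | intermediate
10 | 6-O-tert-butyldimethylsilyl ether of 9 | CC1=C[C@H](O[Si](C)(C)C(C)(C)C)[C@H]2C(C)(C)C[C@H](S(=O)(=O)c3ccccc3)C[C@]2(C)C1=O | intermediate
11 | 8β-methyl epimer of 12 (kinetic hydrogenation product, not isolated) | C[C@H]1C[C@H](O[Si](C)(C)C(C)(C)C)[C@H]2C(C)(C)C[C@H](S(=O)(=O)c3ccccc3)C[C@]2(C)C1=O | intermediate
12 | 6α-(tert-butyldimethylsilyloxy)-2α-(phenylsulfonyl)-4,4,8α,10β-tetramethyl-trans-decalin-9-one | C[C@@H]1C[C@H](O[Si](C)(C)C(C)(C)C)[C@H]2C(C)(C)C[C@H](S(=O)(=O)c3ccccc3)C[C@]2(C)C1=O | intermediate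
13 | (trimethylsilyl)methyllithium | [Li]C[Si](C)(C)C | starting material
14 | 9-hydroxy-9-[(trimethylsilyl)methyl] adduct of 12 (drawn as the epimer from α-face addition, not isolated) | C[C@@H]1C[C@H](O[Si](C)(C)C(C)(C)C)[C@H]2C(C)(C)C[C@H](S(=O)(=O)c3ccccc3)C[C@]2(C)[C@]1(O)C[Si](C)(C)C | intermediate
15 | 6α-(tert-butyldimethylsilyloxy)-9-methylidene-2α-(phenylsulfonyl)-4,4,8α,10β-tetramethyl-trans-decalin | C[C@@H]1C[C@H](O[Si](C)(C)C(C)(C)C)[C@H]2C(C)(C)C[C@H](S(=O)(=O)c3ccccc3)C[C@]2(C)C1=C | intermediate
16 | 6α-(tert-butyldimethylsilyloxy)-9-methylidene-4,4,8α,10β-tetramethyl-trans-decalin | C[C@@H]1C[C@H](O[Si](C)(C)C(C)(C)C)[C@H]2C(C)(C)CCC[C@]2(C)C1=C | intermediate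
17 | 9α,11-epoxide of 16 (oxygen α, C11 β) | C[C@@H]1C[C@H](O[Si](C)(C)C(C)(C)C)[C@H]2C(C)(C)CCC[C@]2(C)[C@@]13CO3 | intermediate
18 | trimethylsulfonium iodide | C[S+](C)C.[I-] | starting material
19 | 6α-(tert-butyldimethylsilyloxy)-9β-ethenyl-4,4,8α,10β-tetramethyl-trans-decalin-9α-ol | C[C@@H]1C[C@H](O[Si](C)(C)C(C)(C)C)[C@H]2C(C)(C)CCC[C@]2(C)[C@@]1(O)C=C | intermediate
20 | 3-bromofuran-2(5H)-one | O=C1OCC=C1Br | starting material
21 | 12-(9-borabicyclo[3.3.1]nonan-9-yl) adduct of 19 (not isolated) | C[C@@H]1C[C@H](O[Si](C)(C)C(C)(C)C)[C@H]2C(C)(C)CCC[C@]2(C)[C@@]1(O)CCB1C2CCCC1CCC2 | intermediate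
22 | 6α-(tert-butyldimethylsilyloxy)-9α-hydroxylabd-13-en-16,15-olide | C[C@@H]1C[C@H](O[Si](C)(C)C(C)(C)C)[C@H]2C(C)(C)CCC[C@]2(C)[C@@]1(O)CCC1=CCOC1=O | intermediate
23 | 6α,9α-dihydroxylabd-13-en-16,15-olide | C[C@@H]1C[C@H](O)[C@H]2C(C)(C)CCC[C@]2(C)[C@@]1(O)CCC1=CCOC1=O | intermediate
24 | acetic anhydride | CC(=O)OC(C)=O | starting material
25 | 6α-acetoxy-9α-hydroxylabd-13-en-16,15-olide (CNP0205088.2) | CC(=O)O[C@H]1C[C@@H](C)[C@](O)(CCC2=CCOC2=O)[C@@]2(C)CCCC(C)(C)[C@H]12 | target

## Step count and least certain steps

Total step count: 13. Longest linear sequence: 13 steps from (R)-carvone 1 (the route is fully linear).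

**Step 3 (key step).** The most likely failure is reduction of the tertiary C4 radical by the excess hydrogen donor before it cyclises, giving the isopropyl compound, because the closure forms a quaternary carbon next to C5 and has to reach an acceptor held on the neopentyl C10. Fallback, from 5: Markovnikov addition of HBr (HBr in AcOH, 0 °C) to the isopropenyl group gives the tertiary bromide F1. Slow addition of Bu3SnH with AIBN in benzene at 80 °C then generates the same C4 radical at a low stationary concentration of hydrogen donor, and the 6-endo Giese closure onto the vinyl sulfone comes back to the route at 6.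

**Step 4.** The axial 6β-hydrogen that must be removed is shielded by two methyls, so dienol ether formation may be slow. The peracid may also attack the C8=C9 enol ether bond instead of C6=C7, or facial selectivity may erode. Fallback, from 6: KOt-Bu in t-BuOH/THF forms the dienolate, and kinetic protonation with cold aqueous acetic acid gives the deconjugated Δ6-9-ketone F2. Buffered mCPBA epoxidises its isolated C6=C7 bond from the α face to the 6α,7α-epoxy ketone F3, and DBU in CH2Cl2 opens the epoxide by E1cB elimination through the C8 enolate, which comes back to the route at 9.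

**Step 10.** The ylide may fail to open the oxirane at a CH2 that is attached to a fully substituted, crowded carbon, or it may act as a base and isomerise the epoxide to an allylic alcohol. Fallback, from 16: OsO4 (cat.) with NMO dihydroxylates the exocyclic alkene from the α face to the 9α,11-diol F4. TEMPO/PhI(OAc)2 oxidises only the primary alcohol to the α-hydroxy aldehyde F5, and Wittig methylenation (Ph3PCH3Br, KN(SiMe3)2, THF) comes back to the route at 19.

**Step 11.** The bromobutenolide may decompose under the basic coupling conditions, and the C9 alkoxide may tie up boron as a cyclic borate so that transmetalation stalls and protodeboronation takes over. Fallback, from 19: 9-BBN followed by NaOH/H2O2 gives the 9,12-diol F6, and TEMPO/PhI(OAc)2 gives the β-hydroxy aldehyde F7. Wittig reaction with the stabilised ylide 3-(triphenylphosphoranylidene)oxolan-2-one in toluene gives the (E)-alkylidene lactone F8, and RhCl3·3H2O in hot ethanol moves the exocyclic double bond into the ring, which comes back to the route at 22 (or at 23 if the silyl ether is lost under these conditions).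

## Further compounds

F1 | step 3 | (5R,6S)-5-(2-bromopropan-2-yl)-2,6-dimethyl-6-[2-(phenylsulfonyl)prop-2-en-1-yl]cyclohex-2-en-1-one | CC1=CC[C@@H](C(C)(C)Br)[C@](C)(CC(=C)S(=O)(=O)c2ccccc2)C1=O
F2 | step 4 | 2α-(phenylsulfonyl)-4,4,8,10β-tetramethyl-5αH-Δ6-octalin-9-one (drawn as the 8β-methyl epimer) | C[C@H]1C=C[C@H]2C(C)(C)C[C@H](S(=O)(=O)c3ccccc3)C[C@]2(C)C1=O
F3 | step 4 | 6α,7α-epoxide of F2 | C[C@H]1[C@@H]3O[C@@H]3[C@H]2C(C)(C)C[C@H](S(=O)(=O)c4ccccc4)C[C@]2(C)C1=O
F4 | step 10 | 6α-(tert-butyldimethylsilyloxy)-9β-(hydroxymethyl)-4,4,8α,10β-tetramethyl-trans-decalin-9α-ol | C[C@@H]1C[C@H](O[Si](C)(C)C(C)(C)C)[C@H]2C(C)(C)CCC[C@]2(C)[C@@]1(O)CO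
F5 | step 10 | 6α-(tert-butyldimethylsilyloxy)-9α-hydroxy-4,4,8α,10β-tetramethyl-trans-decalin-9β-carbaldehyde | C[C@@H]1C[C@H](O[Si](C)(C)C(C)(C)C)[C@H]2C(C)(C)CCC[C@]2(C)[C@@]1(O)C=O
F6 | step 11 | 6α-(tert-butyldimethylsilyloxy)-9β-(2-hydroxyethyl)-4,4,8α,10β-tetramethyl-trans-decalin-9α-ol | C[C@@H]1C[C@H](O[Si](C)(C)C(C)(C)C)[C@H]2C(C)(C)CCC[C@]2(C)[C@@]1(O)CCO
F7 | step 11 | 2-[6α-(tert-butyldimethylsilyloxy)-9α-hydroxy-4,4,8α,10β-tetramethyl-trans-decalin-9β-yl]acetaldehyde | C[C@@H]1C[C@H](O[Si](C)(C)C(C)(C)C)[C@H]2C(C)(C)CCC[C@]2(C)[C@@]1(O)CC=O
F8 | step 11 | (E)-3-{2-[6α-(tert-butyldimethylsilyloxy)-9α-hydroxy-4,4,8α,10β-tetramethyl-trans-decalin-9β-yl]ethylidene}oxolan-2-one | C[C@@H]1C[C@H](O[Si](C)(C)C(C)(C)C)[C@H]2C(C)(C)CCC[C@]2(C)[C@@]1(O)C/C=C1\CCOC1=O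
A1 | alternative 1 | ring B 6,8-diene with a (1,3-dioxolan-2-yl)methyl group on C9 | CC1=C(CC2OCCO2)[C@@]2(C)CCCC(C)(C)[C@@H]2C=C1
A2 | alternative 1 | 6α,9α-endoperoxide of A1 | O1O[C@H]2C=C(C)[C@]1(CC3OCCO3)[C@@]3(C)CCCC(C)(C)[C@H]23
A3 | alternative 2 | 3-[2-(benzyloxy)ethyl]-4-methyl-6-(2,6,6-trimethylcyclohex-1-en-1-yl)oxan-2-one (δ-lactone; C3 as either epimer) | O=C1O[C@H](C2=C(C)CCCC2(C)C)C[C@@H](C)C1CCOCc1ccccc1
A4 | alternative 2 | ring B cyclohexene carboxylic acid with the carboxyl α on C9 and a C5=C6 double bond | C1C=C2C(C)(C)CCC[C@]2(C)[C@@](C(=O)O)(CCOCc3ccccc3)[C@@H]1C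
A5 | alternative 3 | 4,4,7a-trimethyl-2,4,5,6,7,7a-hexahydro-1H-inden-1-one (hydrindenone lacking C8) | O=C1CC=C2C(C)(C)CCC[C@]12C
A6 | alternative 3 | 4,4,8α,10β-tetramethyl-Δ5-octalin-9-one | C[C@@H]1CC=C2C(C)(C)CCC[C@]2(C)C1=O
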